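The earlier runs and the new flask come from a simulation with constants of no real substance.

in all of them: left-handed substrate 0.32 M; right-handed substrate 0.32 M; gas 11 mM (held); free catalyst 0.14 mol%

| charge | added ligand | remark | time |
|---|---|---|---|
| south-east | 0.43 mM | run made earlier |  |
| east | 0.96 mM | run made earlier |  |
| flask | 0.64 mM |  | 2.5 d |

- south-east (time / d: right-handed substrate / %, left-handed substrate / %): 0.625: 48.6, 46.9; 1.25: 46.5, 44.3; 2.08: 43.5, 40.1; 2.50: 43.1, 38.2
- east (time / d: right-handed substrate / %, left-handed substrate / %): 0.625: 48.6, 47.8; 1.25: 47.7, 45.8; 2.08: 45.4, 43.4; 2.50: 44.9, 41.1

(scatter of a reading: 0.3 percentage points)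

- whether the excess of right-handed substrate over left-handed substrate among what is left of the two reaches 90% by 2.5 d (no / yes)
- the highest excess of right-handed substrate over left-handed substrate among what is left of the two up to 2.5 d

- free catalyst is single-handed; left-handed substrate and right-handed substrate are mirror images of each other, charged as a racemate, each of them at the stated concentration
- at the start none of coupling partner is dissolved
- candidate steps: coupling partner + catalyst intermediate A -> free catalyst + left-handed product; free catalyst + left-handed substrate <-> catalyst intermediate A; coupling partner + catalyst intermediate B -> free catalyst + right-handed product; free catalyst + added ligand <-> idle complex; free catalyst + right-handed substrate <-> catalyst intermediate B; coupling partner -> decomposed reagent; gas <-> coupling partner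

The easy step was to take the logarithm of the fraction of each substrate's own charge still there, and call it the log loss. In the south-east run the left-handed log loss ran at 0.102 /d up to the first reading and 0.108 /d up to the last, so it is close to a straight line in time. At the last readings the left-handed log loss over the right-handed one read 1.81 in the south-east run and 1.82 in the east run. This ratio, the selectivity factor, is what I carried, as a reading with its scatter.

The left-handed log loss at the last reading was 0.269 in the south-east run, at 0.43 mM of added ligand, and 0.196 in the east run, at 0.96 mM. Drawing its inverse straight against added ligand, I put the flask at 0.235 by 2.5 d. The gap between the two log losses in the flask is then 0.105. The excess starts from zero and climbs at about half the gap's slope of 0.0420 /d, with no knee while the gap stays small, so its top lies at the end, at 5.25%. An excess of 90% needs a gap of 2.94, which is 28.0 times larger, so my answer was no.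

The forecast said no and 5.1%, within 4.2% to 6.2%, a little below my figure, holding that “selectivity is modest and does not depend on ligand”.

The flask gave no and 4.49%.

    coupling partner + catalyst intermediate A → free catalyst + left-handed product (k = 27.5 /M/min)
    free catalyst + left-handed substrate ⇌ catalyst intermediate A (K = 2.73 /M, k = 32.6 /M/min)
    coupling partner + catalyst intermediate B → free catalyst + right-handed product (k = 10.0 /M/min)
    free catalyst + added ligand ⇌ idle complex, settled at all times (K = 4000 /M)
    free catalyst + right-handed substrate ⇌ catalyst intermediate B (K = 4.50 /M, k = 46.0 /M/min)
    coupling partner → decomposed reagent (k = 5.28 × 10⁻⁴ /min)
    gas ⇌ coupling partner, rate k7*(csat - [coupling partner]) (kL = 0.0271 /min)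

At 2.50 d the flask kept 80% of its left-handed charge and 87% of its right-handed charge. Left until 6.0 d, the same flask reached a top of 11.5%, above the high end the forecast gave for 2.5 d. Read at 10 d, the same flask kept 35% of its left-handed charge unbound, from which the selectivity factor gives 55.6% of the right-handed charge and an excess of 23.4%, where that flask stood at 52% and 20.6%.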